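**Retrosynthetic overview**
1. Target ⇐ removal of six MOM ethers ⇐ 2S-flavanone; ring C is closed last by a catalyst-controlled oxa-Michael addition of a 2'-hydroxychalcone.
2. Chalcone ⇐ Claisen–Schmidt condensation of the ring-A acetophenone (E-hydroxyprenyl chain already in place) with a 2,3-diaryl-2,3-dihydrobenzofuran-5-carbaldehyde.
3. Dihydrobenzofuran aldehyde ⇐ one-pot union of C2v-symmetric 4,6-bis(Boc-oxy)isophthalaldehyde, an aryl Grignard reagent and a chiral benzyl sulfonium ylide. Mono-addition breaks the symmetry, Boc shift and elimination dearomatise ring B to an ortho-quinone methide, and a [4+1] annulation builds ring D with both stereocentres.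
4. Ring-A ketone ⇐ 2,4,6-trihydroxyacetophenone by C-prenylation, bis-MOM protection and E-selective allylic hydroxylation.
5. Ring order: rings A and B are bought as arenes, then ring D (step 6), then ring C (step 9).

Assumption: 4,6-dihydroxyisophthalaldehyde, 1-bromo-3,5-bis(methoxymethoxy)benzene, [4-(methoxymethoxy)phenyl]methanol and (2R,5R)-2,5-dimethylthiolane are bought (the sulfide is otherwise two steps from (2S,5S)-hexane-2,5-diol and is recovered after step 6).

**Route**

Step 1
Reactants: 1 2,4,6-trihydroxyacetophenone; 2 prenyl bromide (1-bromo-3-methylbut-2-ene)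
Product: 3 1-[2,4,6-trihydroxy-3-(3-methylbut-2-en-1-yl)phenyl]ethanone
Conditions: DBU (1.0 equiv), THF, 0 °C → rt, 16 h
Reagents that add atoms: none
Why: Direct C-alkylation of the phloroglucinol-type (vinylogous β-diketone) anion with an allylic bromide gives the mono-C-prenyl ketone at the one available ring position type (C3 ≡ C5); O-alkylated and bis-alkylated material is removed by chromatography.

Step 2
Reactants: 3 1-[2,4,6-trihydroxy-3-(3-methylbut-2-en-1-yl)phenyl]ethanone
Product: 4 1-[2-hydroxy-4,6-bis(methoxymethoxy)-3-(3-methylbut-2-en-1-yl)phenyl]ethanone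
Conditions: MOMCl (2.2 equiv), iPr2NEt, CH2Cl2, 0 °C → rt
Reagents that add atoms: chloromethyl methyl ether, COCCl
Why: Williamson-type acetal ether formation takes the 4- and 6-OH, because the 2-OH between acetyl and prenyl is chelated and hindered; this leaves free exactly the phenol that later closes ring C next to the side chain (8-substituted flavanone).

Step 3
Reactants: 4 1-[2-hydroxy-4,6-bis(methoxymethoxy)-3-(3-methylbut-2-en-1-yl)phenyl]ethanone
Product: 5 1-{2-hydroxy-3-[(2E)-4-hydroxy-3-methylbut-2-en-1-yl]-4,6-bis(methoxymethoxy)phenyl}ethanone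
Conditions: SeO2 (0.3 equiv), t-BuOOH (3 equiv), CH2Cl2, rt, 24 h
Reagents that add atoms: tert-butyl hydroperoxide, CC(C)(C)OO (terminal oxidant; the oxygen atom is relayed by catalytic selenium dioxide, O=[Se]=O)
Why: Catalytic SeO2/t-BuOOH allylic hydroxylation (ene reaction, then [2,3]-sigmatropic shift) oxidises the methyl group trans to the chain of the trisubstituted alkene, which fixes the E geometry; the chelated methyl ketone and the MOM ethers are inert at room temperature.

Step 4
Reactants: 6 4,6-dihydroxybenzene-1,3-dicarbaldehyde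
Product: 7 di-tert-butyl (4,6-diformyl-1,3-phenylene) dicarbonate
Conditions: Boc2O (2.2 equiv), DMAP (10 mol %), THF, 0 °C → rt
Reagents that add atoms: di-tert-butyl dicarbonate, CC(C)(C)OC(=O)OC(=O)OC(C)(C)C
Why: DMAP-catalysed O-acylation of both phenols gives the C2v-symmetric bis(aryl carbonate), which keeps both aldehydes electrophilic and installs the group that later migrates and leaves to generate the quinone methide.

Step 5
Reactants: 8 [4-(methoxymethoxy)phenyl]methanol; 9 (2R,5R)-2,5-dimethylthiolane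
Product: 11 (2R,5R)-1-[4-(methoxymethoxy)benzyl]-2,5-dimethylthiolan-1-ium tetrafluoroborate, via benzylic chloride 10 (not isolated)
Conditions: MsCl, iPr2NEt, CH2Cl2, 0 °C; then 9, NaBF4, CH2Cl2–H2O, rt, 24 h
Reagents that add atoms: sodium tetrafluoroborate, [Na+].F[B-](F)(F)F (counter-ion)
Why: The electron-rich benzylic alcohol is turned into its chloride in situ and S-alkylates the sulfide (SN1/SN2 borderline), with exchange to the non-nucleophilic BF4 counter-ion; the sulfide is C2-symmetric, so sulfur is not a stereocentre and a single salt forms.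

Step 6
Reactants: 7 di-tert-butyl (4,6-diformyl-1,3-phenylene) dicarbonate; 12 1-bromo-3,5-bis(methoxymethoxy)benzene; 11 (2R,5R)-1-[4-(methoxymethoxy)benzyl]-2,5-dimethylthiolan-1-ium tetrafluoroborate
Product: 17 tert-butyl (2R,3R)-3-[3,5-bis(methoxymethoxy)phenyl]-5-formyl-2-[4-(methoxymethoxy)phenyl]-2,3-dihydro-1-benzofuran-6-yl carbonate, via aryl Grignard reagent 13 (not isolated), via magnesium phenoxide benzylic carbonate 14 (not isolated), via sulfonium ylide 15 (not isolated), via ortho-quinone methide 16 (not isolated)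
Conditions: 12, Mg, LiCl, THF, rt; add to 7 (1.0 equiv), THF, −78 °C, 30 min; then ylide 15 [from 11, LiN(SiMe3)2, THF, −78 °C] (0.95 equiv), −78 → −20 °C, 3 h; aq. NH4Cl
Reagents that add atoms: none
Why: Proposed new method: the Grignard reagent adds once to the dialdehyde and the alkoxide takes the neighbouring Boc group through a six-membered transfer, so the new phenoxide, para to the second formyl group, shuts down a second addition (symmetry broken) and on warming expels tert-butyl carbonate to give the dearomatised quinone methide 16; the thiolanium benzylide then adds through one ylide face to the exocyclic carbon (restoring aromaticity) and the phenoxide displaces the sulfide with inversion (5-exo-tet) to give the trans-2,3-diaryl ring, C2 becoming R by analogy with the (S,S)-stilbene oxides this (2R,5R)-sulfide gives with aldehydes (as recalled, not checked here) and C3 becoming R through the anti betaine, any cis isomer being removed by chromatography; the closest known reactions are the generation of ortho-quinone methides from O-Boc salicylaldehydes and Grignard reagents, sulfur-ylide [4+1] annulations of ortho-quinone methides, and chiral-sulfide Corey–Chaykovsky reactions.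

Step 7
Reactants: 17 tert-butyl (2R,3R)-3-[3,5-bis(methoxymethoxy)phenyl]-5-formyl-2-[4-(methoxymethoxy)phenyl]-2,3-dihydro-1-benzofuran-6-yl carbonate
Product: 19 (2R,3R)-3-[3,5-bis(methoxymethoxy)phenyl]-6-(methoxymethoxy)-2-[4-(methoxymethoxy)phenyl]-2,3-dihydro-1-benzofuran-5-carbaldehyde, via phenol 18 (not isolated)
Conditions: K2CO3 (cat.), MeOH, 0 °C; evaporate; then MOMCl, iPr2NEt, CH2Cl2, 0 °C → rt
Reagents that add atoms: chloromethyl methyl ether, COCCl
Why: Methanolysis (transesterification) of the aryl carbonate frees the salicylaldehyde phenol, which is capped as its MOM ether, so that no ortho-phenoxide deactivates the aldehyde in step 8 or opens the flavanone through a quinone methide (C2 epimerisation) in step 9.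

Step 8
Reactants: 5 1-{2-hydroxy-3-[(2E)-4-hydroxy-3-methylbut-2-en-1-yl]-4,6-bis(methoxymethoxy)phenyl}ethanone; 19 (2R,3R)-3-[3,5-bis(methoxymethoxy)phenyl]-6-(methoxymethoxy)-2-[4-(methoxymethoxy)phenyl]-2,3-dihydro-1-benzofuran-5-carbaldehyde
Product: 20 (2E)-3-{(2R,3R)-3-[3,5-bis(methoxymethoxy)phenyl]-6-(methoxymethoxy)-2-[4-(methoxymethoxy)phenyl]-2,3-dihydro-1-benzofuran-5-yl}-1-{2-hydroxy-3-[(2E)-4-hydroxy-3-methylbut-2-en-1-yl]-4,6-bis(methoxymethoxy)phenyl}prop-2-en-1-one
Conditions: KOH (aq. 50 %), EtOH, 0 °C → rt, 36 h; AcOH to pH 6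
Reagents that add atoms: none
Why: Claisen–Schmidt aldol condensation gives the E-chalcone; the MOM ethers, the allylic alcohol and the dihydrobenzofuran (no free para-phenol, hence no quinone-methide ring opening) are stable to hydroxide.

Step 9
Reactants: 20 the chalcone of step 8
Product: 21 (2S)-2-{(2R,3R)-3-[3,5-bis(methoxymethoxy)phenyl]-6-(methoxymethoxy)-2-[4-(methoxymethoxy)phenyl]-2,3-dihydro-1-benzofuran-5-yl}-8-[(2E)-4-hydroxy-3-methylbut-2-en-1-yl]-5,7-bis(methoxymethoxy)-2,3-dihydro-4H-chromen-4-one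
Conditions: N-[3,5-bis(trifluoromethyl)phenyl]thiourea of either 9-amino(9-deoxy)epi-quinidine or 9-amino(9-deoxy)epi-quinine (20 mol %, pseudo-enantiomer chosen for 2S), toluene, rt, 72 h; chromatography
Reagents that add atoms: none
Why: Bifunctional cinchona–thiourea-catalysed intramolecular oxa-Michael addition (6-endo-trig) of the only free phenol, in which the thiourea binds the enone carbonyl and the quinuclidine delivers the phenol to one enone face, sets C2 as S under catalyst control; selectivity on an unactivated chalcone is expected to be modest, and the 2R epimer, being a diastereomer, is removed on silica and recycled by base-mediated ring opening.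

Step 10
Reactants: 21 the hexa-MOM flavanone of step 9
Product: 22 (2S)-2-[(2R,3R)-3-(3,5-dihydroxyphenyl)-6-hydroxy-2-(4-hydroxyphenyl)-2,3-dihydro-1-benzofuran-5-yl]-5,7-dihydroxy-8-[(2E)-4-hydroxy-3-methylbut-2-en-1-yl]-2,3-dihydro-4H-chromen-4-one (CNP0235407.2)
Conditions: 3 M aq. HCl–MeOH–THF (1:4:2), 40 °C, 4 h
Reagents that add atoms: none
Why: Acid-catalysed acetal exchange releases all six phenols as dimethoxymethane under conditions mild enough for the primary allylic alcohol, the 2S centre and the trans-dihydrobenzofuran (the thermodynamic isomer) to survive.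

**Compound list**
1 | 1-(2,4,6-trihydroxyphenyl)ethanone (2,4,6-trihydroxyacetophenone) | CC(=O)c1c(O)cc(O)cc1O | starting material
2 | 1-bromo-3-methylbut-2-ene (prenyl bromide) | CC(C)=CCBr | starting material
3 | 1-[2,4,6-trihydroxy-3-(3-methylbut-2-en-1-yl)phenyl]ethanone | CC(=O)c1c(O)cc(O)c(CC=C(C)C)c1O | intermediate
4 | 1-[2-hydroxy-4,6-bis(methoxymethoxy)-3-(3-methylbut-2-en-1-yl)phenyl]ethanone | CC(=O)c1c(O)c(CC=C(C)C)c(OCOC)cc1OCOC | intermediate
5 | 1-{2-hydroxy-3-[(2E)-4-hydroxy-3-methylbut-2-en-1-yl]-4,6-bis(methoxymethoxy)phenyl}ethanone | CC(=O)c1c(O)c(C/C=C(\C)CO)c(OCOC)cc1OCOC | intermediate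
6 | 4,6-dihydroxybenzene-1,3-dicarbaldehyde | O=Cc1cc(C=O)c(O)cc1O | starting material
7 | di-tert-butyl (4,6-diformyl-1,3-phenylene) dicarbonate | CC(C)(C)OC(=O)Oc1cc(OC(=O)OC(C)(C)C)c(C=O)cc1C=O | intermediate
8 | [4-(methoxymethoxy)phenyl]methanol | COCOc1ccc(CO)cc1 | starting material
9 | (2R,5R)-2,5-dimethylthiolane | C[C@@H]1CC[C@@H](C)S1 | starting material
10 | 1-(chloromethyl)-4-(methoxymethoxy)benzene | COCOc1ccc(CCl)cc1 | intermediate
11 | (2R,5R)-1-[4-(methoxymethoxy)benzyl]-2,5-dimethylthiolan-1-ium tetrafluoroborate | C[C@@H]1CC[C@@H](C)[S+]1Cc1ccc(OCOC)cc1.F[B-](F)(F)F | intermediate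
12 | 1-bromo-3,5-bis(methoxymethoxy)benzene | COCOc1cc(Br)cc(OCOC)c1 | starting material
13 | [3,5-bis(methoxymethoxy)phenyl]magnesium bromide | COCOc1cc([Mg]Br)cc(OCOC)c1 | intermediate
14 | bromomagnesium 2-{[3,5-bis(methoxymethoxy)phenyl][(tert-butoxycarbonyl)oxy]methyl}-5-[(tert-butoxycarbonyl)oxy]-4-formylphenoxide (racemic at the benzylic carbon) | O=Cc1cc(C(OC(=O)OC(C)(C)C)c2cc(OCOC)cc(OCOC)c2)c(O[Mg]Br)cc1OC(=O)OC(C)(C)C | intermediate
15 | (2R,5R)-2,5-dimethylthiolan-1-ium-1-yl [4-(methoxymethoxy)phenyl]methanide (sulfonium ylide) | C[C@@H]1CC[C@@H](C)[S+]1[CH-]c1ccc(OCOC)cc1 | intermediate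
16 | tert-butyl 5-[3,5-bis(methoxymethoxy)benzylidene]-6-formyl-4-oxocyclohexa-1,6-dien-1-yl carbonate (ortho-quinone methide) | O=CC1=CC(=Cc2cc(OCOC)cc(OCOC)c2)C(=O)C=C1OC(=O)OC(C)(C)C | intermediate
17 | tert-butyl (2R,3R)-3-[3,5-bis(methoxymethoxy)phenyl]-5-formyl-2-[4-(methoxymethoxy)phenyl]-2,3-dihydro-1-benzofuran-6-yl carbonate | O=Cc1cc2c(cc1OC(=O)OC(C)(C)C)O[C@@H](c1ccc(OCOC)cc1)[C@@H]2c1cc(OCOC)cc(OCOC)c1 | intermediate
18 | (2R,3R)-3-[3,5-bis(methoxymethoxy)phenyl]-6-hydroxy-2-[4-(methoxymethoxy)phenyl]-2,3-dihydro-1-benzofuran-5-carbaldehyde | O=Cc1cc2c(cc1O)O[C@@H](c1ccc(OCOC)cc1)[C@@H]2c1cc(OCOC)cc(OCOC)c1 | intermediate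
19 | (2R,3R)-3-[3,5-bis(methoxymethoxy)phenyl]-6-(methoxymethoxy)-2-[4-(methoxymethoxy)phenyl]-2,3-dihydro-1-benzofuran-5-carbaldehyde | O=Cc1cc2c(cc1OCOC)O[C@@H](c1ccc(OCOC)cc1)[C@@H]2c1cc(OCOC)cc(OCOC)c1 | intermediate
20 | (2E)-3-{(2R,3R)-3-[3,5-bis(methoxymethoxy)phenyl]-6-(methoxymethoxy)-2-[4-(methoxymethoxy)phenyl]-2,3-dihydro-1-benzofuran-5-yl}-1-{2-hydroxy-3-[(2E)-4-hydroxy-3-methylbut-2-en-1-yl]-4,6-bis(methoxymethoxy)phenyl}prop-2-en-1-one | O=C(/C=C/c1cc2c(cc1OCOC)O[C@@H](c1ccc(OCOC)cc1)[C@@H]2c1cc(OCOC)cc(OCOC)c1)c1c(O)c(C/C=C(\C)CO)c(OCOC)cc1OCOC | intermediate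
21 | (2S)-2-{(2R,3R)-3-[3,5-bis(methoxymethoxy)phenyl]-6-(methoxymethoxy)-2-[4-(methoxymethoxy)phenyl]-2,3-dihydro-1-benzofuran-5-yl}-8-[(2E)-4-hydroxy-3-methylbut-2-en-1-yl]-5,7-bis(methoxymethoxy)-2,3-dihydro-4H-chromen-4-one | C/C(=C\Cc1c(OCOC)cc(OCOC)c2c1O[C@H](c1cc3c(cc1OCOC)O[C@@H](c1ccc(OCOC)cc1)[C@@H]3c1cc(OCOC)cc(OCOC)c1)CC2=O)CO | intermediate
22 | (2S)-2-[(2R,3R)-3-(3,5-dihydroxyphenyl)-6-hydroxy-2-(4-hydroxyphenyl)-2,3-dihydro-1-benzofuran-5-yl]-5,7-dihydroxy-8-[(2E)-4-hydroxy-3-methylbut-2-en-1-yl]-2,3-dihydro-4H-chromen-4-one | C/C(=C\Cc1c(O)cc(O)c2c1O[C@H](c1cc3c(cc1O)O[C@@H](c1ccc(O)cc1)[C@@H]3c1cc(O)cc(O)c1)CC2=O)CO | target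

**Step count and risks**

Total: 10 steps. Longest linear sequence: 6 steps (1 → 2 → 3 → 8 → 9 → 10; the branches through steps 4 or 5 are equally long).

The three steps most likely to fail are 6, 9 and 3.

Step 6 is new chemistry. The ylide may attack the remaining aldehyde, and the absolute sense rests on an analogy with epoxidations. If the chiral ylide is sluggish or gives poor facial control, the stereochemistry is taken out of the cascade and obtained by resolution instead. The fallback sets out from benzylic chloride 10, which is quaternised with tetrahydrothiophene and NaBF4 to the achiral salt 1-[4-(methoxymethoxy)benzyl]thiolan-1-ium tetrafluoroborate F1. Deprotonation with LiN(SiMe3)2 in THF at −78 °C gives the unhindered ylide thiolan-1-ium-1-yl [4-(methoxymethoxy)phenyl]methanide F2. This traps the same quinone methide 16, generated from 7 and 13 exactly as before, under substrate control, giving racemic trans product: 17 together with its enantiomer tert-butyl (2S,3S)-3-[3,5-bis(methoxymethoxy)phenyl]-5-formyl-2-[4-(methoxymethoxy)phenyl]-2,3-dihydro-1-benzofuran-6-yl carbonate F3. Preparative chiral SFC (amylose tris(3,5-dimethylphenylcarbamate) phase) separates them, and the fallback comes back to the route at 17.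

Step 9 may give only modest catalyst control on an unactivated chalcone. The fallback sets out from chalcone 20 and uses thermodynamic cyclisation followed by kinetic resolution. NaOAc in EtOH at 78 °C gives a near 1:1 mixture of 21 and its C2 epimer (2R)-2-{(2R,3R)-3-[3,5-bis(methoxymethoxy)phenyl]-6-(methoxymethoxy)-2-[4-(methoxymethoxy)phenyl]-2,3-dihydro-1-benzofuran-5-yl}-8-[(2E)-4-hydroxy-3-methylbut-2-en-1-yl]-5,7-bis(methoxymethoxy)-2,3-dihydro-4H-chromen-4-one F4. Asymmetric transfer hydrogenation with RuCl[(R,R)-TsDPEN](p-cymene) and HCO2H–Et3N in EtOAc at rt then reduces only the 2R epimer, to the cis alcohol (2R,4R)-2-{(2R,3R)-3-[3,5-bis(methoxymethoxy)phenyl]-6-(methoxymethoxy)-2-[4-(methoxymethoxy)phenyl]-2,3-dihydro-1-benzofuran-5-yl}-8-[(2E)-4-hydroxy-3-methylbut-2-en-1-yl]-5,7-bis(methoxymethoxy)-3,4-dihydro-2H-chromen-4-ol F5. The untouched 2S ketone is separated from the alcohol on silica, and the fallback comes back at 21.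

Step 3 is an allylic oxidation of a phenolic prenyl ketone, which is prone to over-oxidation to the enal and to oxidation of the methyl ketone. The fallback installs the oxidised chain in one C–C bond-forming step and sets out from 1. Treatment with 2-methyl-2-vinyloxirane and Pd(PPh3)4 in THF (0 °C → rt) opens the vinyl epoxide to a π-allyl complex, and C-alkylation at its unsubstituted terminus gives 1-{2,4,6-trihydroxy-3-[(2E)-4-hydroxy-3-methylbut-2-en-1-yl]phenyl}ethanone F6; any Z isomer (expected as a minor product) is removed by crystallisation. MOMCl (2.1 equiv) and iPr2NEt in CH2Cl2 at −20 °C protect the 4- and 6-phenols, and the fallback comes back at 5, bypassing 3 and 4.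

**Further compounds**
F1 | step 6 | 1-[4-(methoxymethoxy)benzyl]thiolan-1-ium tetrafluoroborate | COCOc1ccc(C[S+]2CCCC2)cc1.F[B-](F)(F)F
F2 | step 6 | thiolan-1-ium-1-yl [4-(methoxymethoxy)phenyl]methanide | COCOc1ccc([CH-][S+]2CCCC2)cc1
F3 | step 6 | tert-butyl (2S,3S)-3-[3,5-bis(methoxymethoxy)phenyl]-5-formyl-2-[4-(methoxymethoxy)phenyl]-2,3-dihydro-1-benzofuran-6-yl carbonate | O=Cc1cc2c(cc1OC(=O)OC(C)(C)C)O[C@H](c1ccc(OCOC)cc1)[C@H]2c1cc(OCOC)cc(OCOC)c1
F4 | step 9 | (2R)-2-{(2R,3R)-3-[3,5-bis(methoxymethoxy)phenyl]-6-(methoxymethoxy)-2-[4-(methoxymethoxy)phenyl]-2,3-dihydro-1-benzofuran-5-yl}-8-[(2E)-4-hydroxy-3-methylbut-2-en-1-yl]-5,7-bis(methoxymethoxy)-2,3-dihydro-4H-chromen-4-one | C/C(=C\Cc1c(OCOC)cc(OCOC)c2c1O[C@@H](c1cc3c(cc1OCOC)O[C@@H](c1ccc(OCOC)cc1)[C@@H]3c1cc(OCOC)cc(OCOC)c1)CC2=O)CO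
F5 | step 9 | (2R,4R)-2-{(2R,3R)-3-[3,5-bis(methoxymethoxy)phenyl]-6-(methoxymethoxy)-2-[4-(methoxymethoxy)phenyl]-2,3-dihydro-1-benzofuran-5-yl}-8-[(2E)-4-hydroxy-3-methylbut-2-en-1-yl]-5,7-bis(methoxymethoxy)-3,4-dihydro-2H-chromen-4-ol | C/C(=C\Cc1c(OCOC)cc(OCOC)c2c1O[C@@H](c1cc3c(cc1OCOC)O[C@@H](c1ccc(OCOC)cc1)[C@@H]3c1cc(OCOC)cc(OCOC)c1)C[C@H]2O)CO
F6 | step 3 | 1-{2,4,6-trihydroxy-3-[(2E)-4-hydroxy-3-methylbut-2-en-1-yl]phenyl}ethanone | CC(=O)c1c(O)cc(O)c(C/C=C(\C)CO)c1O
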